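The route rests on disconnecting the O1–C2 bond of ring C together with the C3–OMe bond, which turns the chromone into an aryl alkynyl ketone (C4(=O)–C3≡C2–C1') linking the hexasubstituted ring A to ring B. One treatment with iodine monochloride adds an ortho oxygen of ring A and iodine across the alkyne, closing ring C and leaving C3–I as the handle for the 3-methoxy group. The precursor carries benzyl on both ortho oxygens and the para oxygen of ring A and on the ring B phenol; because the 6,8-dimethoxy pattern makes the two ortho oxygens equivalent, no regioisomer can arise, the attacking ether leaves as benzyl chloride, and a single hydrogenolysis ends the synthesis.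

Key step: step 11

Remark: the target has no stereocentre; alcohol 16 is formed as a racemate and its carbinol carbon becomes the C4 carbonyl in step 10. Chromone numbering (O1, C2–C8, primed locants for ring B) is used throughout, and the iminium salts 2, 8 and 12 are drawn as chlorides.

Step 1
Reactants: 1 phloroglucinol
Product: 3 2,4,6-trihydroxybenzene-1,3-dicarbaldehyde, via bis-iminium dichloride 2 (not isolated)
Conditions: POCl3 (2.3 equiv), DMF, dioxane, 0 °C → rt; then ice–water
Reagents that add atoms: N,N-dimethylformamide, CN(C)C=O; water, O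
Why: Twofold Vilsmeier–Haack formylation, for which the free triphenol is nucleophilic enough to accept two chloroiminium units, while the two iminium groups deactivate the last ring position and the reagent stoichiometry stops the reaction there.

Step 2
Reactants: 3 2,4,6-trihydroxybenzene-1,3-dicarbaldehyde
Product: 4 2,4,6-tris(benzyloxy)benzene-1,3-dicarbaldehyde
Conditions: BnBr (3.6 equiv), K2CO3, DMF, 70 °C
Reagents that add atoms: benzyl bromide, BrCc1ccccc1
Why: Williamson etherification, in which carbonate in a dipolar aprotic solvent should favour O- over C-alkylation of the acceptor-substituted phloroglucinol, and heating drives the chelated hydroxyl groups to full conversion.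

Step 3
Reactants: 4 2,4,6-tris(benzyloxy)benzene-1,3-dicarbaldehyde
Product: 6 2,4,6-tris(benzyloxy)benzene-1,3-diol, via bis-formate 5 (not isolated)
Conditions: mCPBA (2.4 equiv), CH2Cl2, 0 °C → rt; aq NaHCO3 wash; then K2CO3 (cat.), MeOH, rt, under N2
Reagents that add atoms: 3-chloroperoxybenzoic acid, OOC(=O)c1cccc(Cl)c1
Why: Twofold Baeyer–Villiger (Dakin-type) oxidation, in which the trialkoxy-substituted aryl group migrates in preference to hydrogen, followed by methanolysis of the aryl formates under conditions that leave benzyl ethers untouched; the air-sensitive diol is carried on at once.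

Step 4
Reactants: 6 2,4,6-tris(benzyloxy)benzene-1,3-diol
Product: 7 1,3,5-tris(benzyloxy)-2,4-dimethoxybenzene
Conditions: MeI, K2CO3, DMF, rt, under N2
Reagents that add atoms: iodomethane, CI
Why: Williamson methylation of two flanked phenols, for which the small electrophile and DMF should overcome the hindrance.

Step 5
Reactants: 7 1,3,5-tris(benzyloxy)-2,4-dimethoxybenzene
Product: 9 2,4,6-tris(benzyloxy)-3,5-dimethoxybenzaldehyde, via iminium chloride 8 (not isolated)
Conditions: POCl3, DMF, 0 → 70 °C; then ice–water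
Reagents that add atoms: N,N-dimethylformamide, CN(C)C=O; water, O
Why: Vilsmeier–Haack formylation at the only free ring position, which is activated by two ortho and one para oxygen, under conditions that benzyl aryl ethers are known to tolerate.

Step 6
Reactants: 10 2,4-dimethoxyphenol
Product: 11 1-(benzyloxy)-2,4-dimethoxybenzene
Conditions: BnBr, K2CO3, acetone, reflux
Reagents that add atoms: benzyl bromide, BrCc1ccccc1
Why: Williamson etherification of an unhindered phenol.

Step 7
Reactants: 11 1-(benzyloxy)-2,4-dimethoxybenzene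
Product: 13 5-(benzyloxy)-2,4-dimethoxybenzaldehyde, via iminium chloride 12 (not isolated)
Conditions: POCl3, DMF, 0 → 60 °C; then ice–water
Reagents that add atoms: N,N-dimethylformamide, CN(C)C=O; water, O
Why: Vilsmeier–Haack formylation, directed to C5 because that position is para to one methoxy group and ortho to the other, whereas C3 is flanked on both sides and C6 is activated only by the benzyloxy group, as in the formylation of 1,2,4-trialkoxybenzenes.

Step 8
Reactants: 13 5-(benzyloxy)-2,4-dimethoxybenzaldehyde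
Product: 14 1-(benzyloxy)-5-ethynyl-2,4-dimethoxybenzene
Conditions: dimethyl (1-diazo-2-oxopropyl)phosphonate, K2CO3, MeOH–THF, rt
Reagents that add atoms: dimethyl (1-diazo-2-oxopropyl)phosphonate, CC(=O)C(=[N+]=[N-])P(=O)(OC)OC
Why: Seyferth–Gilbert homologation in the Ohira–Bestmann variant, which converts aryl aldehydes, electron-rich ones included, into terminal alkynes under mild carbonate conditions.

Step 9
Reactants: 14 1-(benzyloxy)-5-ethynyl-2,4-dimethoxybenzene; 9 2,4,6-tris(benzyloxy)-3,5-dimethoxybenzaldehyde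
Product: 16 rac-3-[5-(benzyloxy)-2,4-dimethoxyphenyl]-1-[2,4,6-tris(benzyloxy)-3,5-dimethoxyphenyl]prop-2-yn-1-ol, via lithium acetylide 15 (not isolated)
Conditions: n-BuLi, THF, −78 °C; then 9, −78 → 0 °C; H2O quench
Reagents that add atoms: none
Why: 1,2-Addition of a lithium acetylide to an aldehyde, for which the slim nucleophile should reach the doubly ortho-substituted carbonyl; the new carbinol centre is formed without control because it is oxidized in the next step, and the neutral quench protects the ionization-prone alcohol.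

Step 10
Reactants: 16 rac-3-[5-(benzyloxy)-2,4-dimethoxyphenyl]-1-[2,4,6-tris(benzyloxy)-3,5-dimethoxyphenyl]prop-2-yn-1-ol
Product: 17 3-[5-(benzyloxy)-2,4-dimethoxyphenyl]-1-[2,4,6-tris(benzyloxy)-3,5-dimethoxyphenyl]prop-2-yn-1-one
Conditions: activated MnO2 (excess), CH2Cl2, rt
Reagents that add atoms: none
Why: Manganese dioxide oxidation of a benzylic and propargylic alcohol, a neutral heterogeneous method that leaves the alkyne, the benzyl ethers and the electron-rich rings alone.

Step 11
Reactants: 17 3-[5-(benzyloxy)-2,4-dimethoxyphenyl]-1-[2,4,6-tris(benzyloxy)-3,5-dimethoxyphenyl]prop-2-yn-1-one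
Product: 18 5,7-bis(benzyloxy)-2-[5-(benzyloxy)-2,4-dimethoxyphenyl]-3-iodo-6,8-dimethoxy-4H-chromen-4-one
Conditions: ICl (1.2 equiv), CH2Cl2, −78 °C; aq Na2S2O3
Reagents that add atoms: iodine monochloride, ClI
Why: ICl delivers an iodonium ion to the ynone triple bond; positive charge builds at C2, the carbon β to the carbonyl and benzylic to the 2,4-dialkoxy ring B, one ortho benzyloxy oxygen of ring A attacks it anti to iodine, and chloride then removes the benzyl group from the resulting oxonium ion as benzyl chloride. The closest known reaction type is the iodine monochloride-induced cyclization of 2-alkoxyaryl alkynyl ketones to 3-iodochromones. Ring C, the only ring formed, closes in the 6-endo-dig mode, and no stereocentre is created. The selectivity needed is 6-endo over 5-exo closure (which would give an aurone-type benzofuranone); it is secured by the ynone polarization, reinforced by the ortho and para methoxy groups of ring B, which stabilize charge at C2 and not at C3, and for the same reason the 2'-methoxy oxygen of ring B, which could only reach C3, should not compete. Because the two ortho oxygens of ring A are equivalent, either one gives the same chromone, and since ring A has no free position only ring B could be iodinated, which −78 °C and a small excess of ICl should prevent.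

Step 12
Reactants: 18 5,7-bis(benzyloxy)-2-[5-(benzyloxy)-2,4-dimethoxyphenyl]-3-iodo-6,8-dimethoxy-4H-chromen-4-one
Product: 19 5,7-bis(benzyloxy)-2-[5-(benzyloxy)-2,4-dimethoxyphenyl]-3,6,8-trimethoxy-4H-chromen-4-one
Conditions: CuI (20 mol %), 3,4,7,8-tetramethyl-1,10-phenanthroline (40 mol %), Cs2CO3, MeOH–toluene, 80 °C, sealed tube
Reagents that add atoms: methanol, CO
Why: Ullmann-type CuI-catalysed C–O coupling of an alkenyl iodide with an aliphatic alcohol, with carbonate in place of free methoxide to keep the concentration of the nucleophile that could attack C2 of the chromone low.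

Step 13
Reactants: 19 5,7-bis(benzyloxy)-2-[5-(benzyloxy)-2,4-dimethoxyphenyl]-3,6,8-trimethoxy-4H-chromen-4-one
Product: 20 5,7-dihydroxy-2-(5-hydroxy-2,4-dimethoxyphenyl)-3,6,8-trimethoxy-4H-chromen-4-one
Conditions: H2 (1 atm), 10% Pd/C, EtOAc–MeOH, rt
Reagents that add atoms: none
Why: Catalytic hydrogenolysis of three benzyl aryl ethers, under which the methyl ethers and the tetrasubstituted C2=C3 bond of the chromone should remain intact.

Compound list
1 | phloroglucinol (benzene-1,3,5-triol) | Oc1cc(O)cc(O)c1 | starting material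
2 | 2,4-bis[(dimethyliminio)methyl]benzene-1,3,5-triol dichloride | C[N+](C)=Cc1c(O)cc(O)c(C=[N+](C)C)c1O.[Cl-].[Cl-] | intermediate
3 | 2,4,6-trihydroxybenzene-1,3-dicarbaldehyde | O=Cc1c(O)cc(O)c(C=O)c1O | intermediate
4 | 2,4,6-tris(benzyloxy)benzene-1,3-dicarbaldehyde | O=Cc1c(OCc2ccccc2)cc(OCc2ccccc2)c(C=O)c1OCc1ccccc1 | intermediate
5 | 2,4,6-tris(benzyloxy)benzene-1,3-diyl diformate | O=COc1c(OCc2ccccc2)cc(OCc2ccccc2)c(OC=O)c1OCc1ccccc1 | intermediate
6 | 2,4,6-tris(benzyloxy)benzene-1,3-diol | Oc1c(OCc2ccccc2)cc(OCc2ccccc2)c(O)c1OCc1ccccc1 | intermediate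
7 | 1,3,5-tris(benzyloxy)-2,4-dimethoxybenzene | COc1c(OCc2ccccc2)cc(OCc2ccccc2)c(OC)c1OCc1ccccc1 | intermediate
8 | N-{[2,4,6-tris(benzyloxy)-3,5-dimethoxyphenyl]methylidene}-N-methylmethanaminium chloride | COc1c(OCc2ccccc2)c(C=[N+](C)C)c(OCc2ccccc2)c(OC)c1OCc1ccccc1.[Cl-] | intermediate
9 | 2,4,6-tris(benzyloxy)-3,5-dimethoxybenzaldehyde | COc1c(OCc2ccccc2)c(C=O)c(OCc2ccccc2)c(OC)c1OCc1ccccc1 | intermediate
10 | 2,4-dimethoxyphenol | COc1ccc(O)c(OC)c1 | starting material
11 | 1-(benzyloxy)-2,4-dimethoxybenzene | COc1ccc(OCc2ccccc2)c(OC)c1 | intermediate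
12 | N-{[5-(benzyloxy)-2,4-dimethoxyphenyl]methylidene}-N-methylmethanaminium chloride | COc1cc(OC)c(C=[N+](C)C)cc1OCc1ccccc1.[Cl-] | intermediate
13 | 5-(benzyloxy)-2,4-dimethoxybenzaldehyde | COc1cc(OC)c(C=O)cc1OCc1ccccc1 | intermediate
14 | 1-(benzyloxy)-5-ethynyl-2,4-dimethoxybenzene | COc1cc(OC)c(C#C)cc1OCc1ccccc1 | intermediate
15 | lithium [5-(benzyloxy)-2,4-dimethoxyphenyl]acetylide | [Li]C#Cc1cc(OCc2ccccc2)c(OC)cc1OC | intermediate
16 | rac-3-[5-(benzyloxy)-2,4-dimethoxyphenyl]-1-[2,4,6-tris(benzyloxy)-3,5-dimethoxyphenyl]prop-2-yn-1-ol (racemate, no defined configuration) | COc1cc(OC)c(C#CC(O)c2c(OCc3ccccc3)c(OC)c(OCc3ccccc3)c(OC)c2OCc2ccccc2)cc1OCc1ccccc1 | intermediate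
17 | 3-[5-(benzyloxy)-2,4-dimethoxyphenyl]-1-[2,4,6-tris(benzyloxy)-3,5-dimethoxyphenyl]prop-2-yn-1-one | COc1cc(OC)c(C#CC(=O)c2c(OCc3ccccc3)c(OC)c(OCc3ccccc3)c(OC)c2OCc2ccccc2)cc1OCc1ccccc1 | intermediate
18 | 5,7-bis(benzyloxy)-2-[5-(benzyloxy)-2,4-dimethoxyphenyl]-3-iodo-6,8-dimethoxy-4H-chromen-4-one | COc1cc(OC)c(-c2oc3c(OC)c(OCc4ccccc4)c(OC)c(OCc4ccccc4)c3c(=O)c2I)cc1OCc1ccccc1 | intermediate
19 | 5,7-bis(benzyloxy)-2-[5-(benzyloxy)-2,4-dimethoxyphenyl]-3,6,8-trimethoxy-4H-chromen-4-one | COc1cc(OC)c(-c2oc3c(OC)c(OCc4ccccc4)c(OC)c(OCc4ccccc4)c3c(=O)c2OC)cc1OCc1ccccc1 | intermediate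
20 | 5,7-dihydroxy-2-(5-hydroxy-2,4-dimethoxyphenyl)-3,6,8-trimethoxy-4H-chromen-4-one (no stereocentre) | COc1cc(OC)c(-c2oc3c(OC)c(O)c(OC)c(O)c3c(=O)c2OC)cc1O | target

Total step count: 13 (ring A aldehyde in steps 1–5, ring B alkyne in steps 6–8, union and endgame in steps 9–13).
Longest linear sequence: 10 steps (steps 1–5 and 9–13, from phloroglucinol).

Steps most likely to fail

Step 11. The ring closure may be diverted into the 5-exo mode, ICl may simply add across the triple bond without cyclization, ring B may be iodinated, or the oxonium ion may fail to lose its benzyl group cleanly. The fallback closes ring C with a free phenol and introduces iodine afterwards. It sets out from 17: chelation-controlled removal of one benzyl group ortho to the ketone with BCl3 (1 equiv, CH2Cl2, −78 °C) should give 1-[2,4-bis(benzyloxy)-6-hydroxy-3,5-dimethoxyphenyl]-3-[5-(benzyloxy)-2,4-dimethoxyphenyl]prop-2-yn-1-one F1. DMAP-catalysed 6-endo oxa-Michael closure (DMF, rt) should then give the 3-unsubstituted flavone 5,7-bis(benzyloxy)-2-[5-(benzyloxy)-2,4-dimethoxyphenyl]-6,8-dimethoxy-4H-chromen-4-one F2. Deprotonation at C3 with LiN(i-Pr)2 (THF, −78 °C) gives the 3-lithioflavone F3, and quenching with I2 brings the sequence back to the route at 18.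

Step 12. Hydrodeiodination at the crowded C3 position, or attack of methoxide at C2 with opening of ring C, may outrun the C–O coupling. The fallback replaces the coupling by metalation and oxidation. It sets out from 18: iodine–magnesium exchange with i-PrMgCl·LiCl (THF, −40 °C) should give the 3-magnesiated flavone F4, which is trapped with B(OMe)3 as the dimethyl boronate F5. Oxidation with H2O2 in AcOH should give the flavonol 5,7-bis(benzyloxy)-2-[5-(benzyloxy)-2,4-dimethoxyphenyl]-3-hydroxy-6,8-dimethoxy-4H-chromen-4-one F6, and methylation with MeI and K2CO3 in acetone comes back to the route at 19.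

Step 5. Electrophilic substitution at the last, crowded ring position may be sluggish, and prolonged heating may cost a benzyl group ortho to the iminium carbon. The fallback introduces the formyl group through an organolithium. It sets out from 7: bromination with NBS (MeCN, 0 °C) should give 1,3,5-tris(benzyloxy)-2-bromo-4,6-dimethoxybenzene F7, bromine–lithium exchange with n-BuLi (THF, −78 °C) gives the aryllithium F8, and quenching with DMF followed by aqueous work-up comes back to the route at 9.

Further compounds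
F1 | step 11 | 1-[2,4-bis(benzyloxy)-6-hydroxy-3,5-dimethoxyphenyl]-3-[5-(benzyloxy)-2,4-dimethoxyphenyl]prop-2-yn-1-one | COc1cc(OC)c(C#CC(=O)c2c(O)c(OC)c(OCc3ccccc3)c(OC)c2OCc2ccccc2)cc1OCc1ccccc1
F2 | step 11 | 5,7-bis(benzyloxy)-2-[5-(benzyloxy)-2,4-dimethoxyphenyl]-6,8-dimethoxy-4H-chromen-4-one | COc1cc(OC)c(-c2cc(=O)c3c(OCc4ccccc4)c(OC)c(OCc4ccccc4)c(OC)c3o2)cc1OCc1ccccc1
F3 | step 11 | {5,7-bis(benzyloxy)-2-[5-(benzyloxy)-2,4-dimethoxyphenyl]-6,8-dimethoxy-4-oxo-4H-chromen-3-yl}lithium | COc1cc(OC)c(-c2oc3c(OC)c(OCc4ccccc4)c(OC)c(OCc4ccccc4)c3c(=O)c2[Li])cc1OCc1ccccc1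
F4 | step 12 | {5,7-bis(benzyloxy)-2-[5-(benzyloxy)-2,4-dimethoxyphenyl]-6,8-dimethoxy-4-oxo-4H-chromen-3-yl}magnesium chloride | COc1cc(OC)c(-c2oc3c(OC)c(OCc4ccccc4)c(OC)c(OCc4ccccc4)c3c(=O)c2[Mg]Cl)cc1OCc1ccccc1
F5 | step 12 | dimethyl {5,7-bis(benzyloxy)-2-[5-(benzyloxy)-2,4-dimethoxyphenyl]-6,8-dimethoxy-4-oxo-4H-chromen-3-yl}boronate | COc1cc(OC)c(-c2oc3c(OC)c(OCc4ccccc4)c(OC)c(OCc4ccccc4)c3c(=O)c2B(OC)OC)cc1OCc1ccccc1
F6 | step 12 | 5,7-bis(benzyloxy)-2-[5-(benzyloxy)-2,4-dimethoxyphenyl]-3-hydroxy-6,8-dimethoxy-4H-chromen-4-one | COc1cc(OC)c(-c2oc3c(OC)c(OCc4ccccc4)c(OC)c(OCc4ccccc4)c3c(=O)c2O)cc1OCc1ccccc1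
F7 | step 5 | 1,3,5-tris(benzyloxy)-2-bromo-4,6-dimethoxybenzene | COc1c(OCc2ccccc2)c(Br)c(OCc2ccccc2)c(OC)c1OCc1ccccc1
F8 | step 5 | [2,4,6-tris(benzyloxy)-3,5-dimethoxyphenyl]lithium | COc1c(OCc2ccccc2)c([Li])c(OCc2ccccc2)c(OC)c1OCc1ccccc1
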